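**Assumption:** 2,4,6-trihydroxybenzophenone, 3-chloro-3-methylbut-1-yne and geranyl bromide are bought; the single stereocentre of the target (chroman C3) is R.

## Retrosynthetic overview

1. Target 10 ⇒ chromanol 8 + geranyl bromide 9: C-geranylation at C6, the only free ring carbon, done last.
2. 8 ⇒ chroman-3-one 6: enantioselective ketone reduction sets C3 (R), and the two MOM groups come off in the same flask.
3. 6 ⇒ aryl 1,1-dimethylpropargyl ether 4: the C4–C4a bond is made by attack of the arene on an α-oxo gold carbene (an enolonium equivalent made from the terminal alkyne), joining two normally nucleophilic carbons.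
4. 4 ⇒ phenol 2 + chloride 3; 2 ⇒ 1 by double MOM protection, which leaves only the hydrogen-bonded ortho OH (the future ring oxygen) free.
5. Ring order: both carbocycles are bought with 1; the pyran ring is the only ring formed (step 3).

## Route

**Step 1**
Reactants: 1 2,4,6-trihydroxybenzophenone
Product: 2 [2-hydroxy-4,6-bis(methoxymethoxy)phenyl](phenyl)methanone
Conditions: MOMCl (2.2 equiv), iPr2NEt (3 equiv), CH2Cl2, 0 °C → rt
Reagents that add atoms: chloromethyl methyl ether (MOMCl), COCCl
Why: Williamson-type O-alkylation caps the para OH and one ortho OH, while the remaining ortho OH stays locked in the hydrogen bond to the benzoyl carbonyl, which singles out the oxygen that becomes O1 of the chroman.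

**Step 2**
Reactants: 2 [2-hydroxy-4,6-bis(methoxymethoxy)phenyl](phenyl)methanone; 3 3-chloro-3-methylbut-1-yne
Product: 4 [2,4-bis(methoxymethoxy)-6-(2-methylbut-3-yn-2-yloxy)phenyl](phenyl)methanone
Conditions: 3 (2 equiv), DBU (2.5 equiv), CuCl2·2H2O (1 mol%), MeCN, 0 °C → rt
Reagents that add atoms: none
Why: Copper-catalysed propargylic substitution (copper acetylide/allenylidene, SN1-like) forms tertiary propargyl aryl ethers even from hindered, hydrogen-bonded phenoxides where SN2 is impossible.

**Step 3 (key step)**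
Reactants: 4 [2,4-bis(methoxymethoxy)-6-(2-methylbut-3-yn-2-yloxy)phenyl](phenyl)methanone
Product: 6 [5,7-bis(methoxymethoxy)-2,2-dimethyl-3-oxochroman-8-yl](phenyl)methanone, via α-oxo gold carbene 5 (not isolated)
Conditions: Me4tBuXPhosAuNTf2 (5 mol%), 2,6-dichloropyridine N-oxide (1.3 equiv), ClCH2CH2Cl, rt (Me4tBuXPhos = di-tert-butyl(3,4,5,6-tetramethyl-2',4',6'-triisopropylbiphenyl-2-yl)phosphine)
Reagents that add atoms: 2,6-dichloropyridine N-oxide, [O-][n+]1c(Cl)cccc1Cl
Why: Gold-catalysed alkyne oxidation delivers oxygen to the internal alkyne carbon and leaves an electrophilic α-oxo gold carbene at the terminal carbon (a would-be enolate carbon turned into an enolonium equivalent), which the electron-rich arene carbon ortho to the ether attacks in a 6-ring Friedel–Crafts-type closure to form C4–C4a.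

**Step 4**
Reactants: 6 [5,7-bis(methoxymethoxy)-2,2-dimethyl-3-oxochroman-8-yl](phenyl)methanone
Product: 8 (R)-(3,5,7-trihydroxy-2,2-dimethylchroman-8-yl)(phenyl)methanone, via bis-MOM alcohol 7 (not isolated)
Conditions: (S)-Me-CBS (10 mol%), BH3·SMe2 (0.7 equiv), THF, −20 °C; then MeOH, conc. HCl, 45 °C
Reagents that add atoms: none
Why: Corey–Bakshi–Shibata reduction, in which quaternary C2 is the large group and the C4 methylene the small one, so the (S)-oxazaborolidine gives the (R)-carbinol while the hindered di-ortho-substituted diaryl ketone reacts far more slowly; the methanolic HCl quench then cleaves both MOM acetals by acetal exchange without touching C3.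

**Step 5**
Reactants: 8 (R)-(3,5,7-trihydroxy-2,2-dimethylchroman-8-yl)(phenyl)methanone; 9 geranyl bromide, (E)-1-bromo-3,7-dimethylocta-2,6-diene
Product: 10 [(3R)-6-[(2E)-3,7-dimethylocta-2,6-dien-1-yl]-3,5,7-trihydroxy-2,2-dimethylchroman-8-yl](phenyl)methanone (target)
Conditions: DBU (1.1 equiv), THF, 0 °C; 9 (1.1 equiv), → rt
Reagents that add atoms: none
Why: C-alkylation of the ambident acylphloroglucinol-type phenoxide (SN2 at the primary allylic bromide, E geometry kept) goes to C6, the only free ring carbon and ortho to both phenols, and leaves the C3 stereocentre untouched.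

## Compound list

1 | 2,4,6-trihydroxybenzophenone | O=C(c1ccccc1)c1c(O)cc(O)cc1O | starting material
2 | [2-hydroxy-4,6-bis(methoxymethoxy)phenyl](phenyl)methanone | O=C(c1ccccc1)c1c(O)cc(OCOC)cc1OCOC | intermediate
3 | 3-chloro-3-methylbut-1-yne | C#CC(C)(C)Cl | starting material
4 | [2,4-bis(methoxymethoxy)-6-(2-methylbut-3-yn-2-yloxy)phenyl](phenyl)methanone | C#CC(C)(C)Oc1cc(OCOC)cc(OCOC)c1C(=O)c1ccccc1 | intermediate
5 | α-oxo gold carbene, {(Me4tBuXPhos)Au=CH–C(=O)–C(CH3)2–O–Ar}+ NTf2−, Ar = 2-benzoyl-3,5-bis(methoxymethoxy)phenyl | CC(C)(Oc1cc(OCOC)cc(OCOC)c1C(=O)c1ccccc1)C(=O)C=[Au][P+](C(C)(C)C)(C(C)(C)C)c1c(C)c(C)c(C)c(C)c1-c1c(C(C)C)cc(C(C)C)cc1C(C)C.[N-](S(=O)(=O)C(F)(F)F)S(=O)(=O)C(F)(F)F | intermediate (not isolated)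
6 | [5,7-bis(methoxymethoxy)-2,2-dimethyl-3-oxochroman-8-yl](phenyl)methanone | CC1(C)Oc2c(C(=O)c3ccccc3)c(OCOC)cc(OCOC)c2CC1=O | intermediate
7 | (R)-[3-hydroxy-5,7-bis(methoxymethoxy)-2,2-dimethylchroman-8-yl](phenyl)methanone | CC1(C)Oc2c(C(=O)c3ccccc3)c(OCOC)cc(OCOC)c2C[C@H]1O | intermediate (not isolated)
8 | (R)-(3,5,7-trihydroxy-2,2-dimethylchroman-8-yl)(phenyl)methanone | CC1(C)Oc2c(C(=O)c3ccccc3)c(O)cc(O)c2C[C@H]1O | intermediate
9 | geranyl bromide, (E)-1-bromo-3,7-dimethylocta-2,6-diene | CC(C)=CCC/C(C)=C/CBr | starting material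
10 | [(3R)-6-[(2E)-3,7-dimethylocta-2,6-dien-1-yl]-3,5,7-trihydroxy-2,2-dimethylchroman-8-yl](phenyl)methanone | CC(C)=CCC/C(C)=C/Cc1c(O)c2c(c(C(=O)c3ccccc3)c1O)OC(C)(C)[C@H](O)C2 | target

## Step count

Total steps: 5. Longest linear sequence: 5 (from 1; 3 and 9 are bought).

## Three steps most likely to fail, each with one fallback

**Step 3 (gold oxidation/cyclisation).** The very electron-rich arene may add directly to the gold-activated alkyne and give a 2H-chromene, the tertiary propargyl ether may ionise, or the carbene may be over-oxidised. The fallback keeps the enolonium logic but generates it as a rhodium carbenoid from a diazoketone; it sets out from 2 and comes back at 6, so it also bypasses step 2. Phenol 2 is O-alkylated with commercial 3-bromo-3-methylbutan-2-one (Cs2CO3, DMF, 50 °C) to give the aryloxy methyl ketone F1. Its only enolisable position is deprotonated with LiN(SiMe3)2 (THF, −78 °C) and acylated with CF3CO2CH2CF3 to the trifluoroacetyl diketone F2 (not isolated). Detrifluoroacetylative diazo transfer (MsN3, Et3N, H2O, MeCN) then gives the α-diazoketone F3. Rh2(OAc)4 (1 mol%, CH2Cl2, rt) forms the rhodium carbenoid, which substitutes the ortho arene carbon and closes the ring to 6.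

**Step 5 (C- versus O-geranylation).** O-alkylation at the 5-OH and dearomatising double alkylation compete, and yields for this type of phenoxide alkylation are typically modest. The fallback sets out from 8 and comes back at 10. It replaces the phenoxide SN2 by an acid-surface Friedel–Crafts allylation of the neutral phenol: 8 and geraniol are heated on acidic Al2O3 in ClCH2CH2Cl at reflux. The allyl cation is delivered ortho to the phenolic OH groups, which means C6. No new compound arises on this path (F0).

**Step 4 (enantioselectivity and chemoselectivity of the reduction).** The "small" side of the ketone is a benzylic methylene, so the ee may be moderate, and borane could begin to touch the diaryl ketone. The fallback sets out from 6 and comes back at 8. It is a reduction–resolution–recycle sequence. NaBH4 (MeOH, −40 °C) reduces only the ring ketone to the racemic alcohol F4. A lipase (Burkholderia cepacia lipase, vinyl acetate, tert-butyl methyl ether, 40 °C) acetylates the (R)-enantiomer, as the Kazlauskas rule predicts, to the (R)-acetate F5 and leaves the (S)-alcohol F6. After chromatography, F5 in MeOH/conc. HCl at 45 °C loses the acetyl and both MOM groups to give 8. F6 is oxidised back to 6 with Dess–Martin periodinane and recycled. The hindered neopentyl-type alcohol may acylate slowly, which is the weak point of this fallback.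

## Further compounds

F1 | step 3 | [2,4-bis(methoxymethoxy)-6-(2-methyl-3-oxobutan-2-yloxy)phenyl](phenyl)methanone | CC(=O)C(C)(C)Oc1cc(OCOC)cc(OCOC)c1C(=O)c1ccccc1
F2 | step 3 | 5-[2-benzoyl-3,5-bis(methoxymethoxy)phenoxy]-1,1,1-trifluoro-5-methylhexane-2,4-dione | O=C(CC(=O)C(C)(C)Oc1cc(OCOC)cc(OCOC)c1C(=O)c1ccccc1)C(F)(F)F
F3 | step 3 | [2-(4-diazo-2-methyl-3-oxobutan-2-yloxy)-4,6-bis(methoxymethoxy)phenyl](phenyl)methanone | [N-]=[N+]=CC(=O)C(C)(C)Oc1cc(OCOC)cc(OCOC)c1C(=O)c1ccccc1
F4 | step 4 | racemic [3-hydroxy-5,7-bis(methoxymethoxy)-2,2-dimethylchroman-8-yl](phenyl)methanone | CC1(C)Oc2c(C(=O)c3ccccc3)c(OCOC)cc(OCOC)c2CC1O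
F5 | step 4 | (R)-8-benzoyl-5,7-bis(methoxymethoxy)-2,2-dimethylchroman-3-yl acetate | CC1(C)Oc2c(C(=O)c3ccccc3)c(OCOC)cc(OCOC)c2C[C@H]1OC(C)=O
F6 | step 4 | (S)-[3-hydroxy-5,7-bis(methoxymethoxy)-2,2-dimethylchroman-8-yl](phenyl)methanone | CC1(C)Oc2c(C(=O)c3ccccc3)c(OCOC)cc(OCOC)c2C[C@@H]1O
F0 | step 5 | none | none
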